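## The problem

Compound 15 is a 2,5-diaryl-3,4-bis(acetoxymethyl)oxolane, a 7,7′-epoxylignan made of two C6–C3 halves. The ring O1–C2–C3–C4–C5 carries four contiguous stereocentres, (2R,3S,4R,5S), in a meso array. Both catechol rings lie on one face and both CH2OAc groups on the other, so the neighbours are 2,3-trans, 3,4-cis and 4,5-trans, and a mirror plane runs through O1 and the midpoint of C3–C4. C2 and C5 are benzylic ether carbons para to a phenol. They can open to quinone methides and close again, so they can be corrected late and will follow C3 and C4 into the aryl-trans arrangement. C3 and C4 carry no activating group. Their cis relationship is fixed when the C3–C4 bond is made, and this is the real stereochemical problem. The sensitive groups are the catechols (air, base, o-quinone chemistry), the primary acetates (base, hydride, nucleophiles) and the benzylic ring C–O bonds (strong acid, forcing hydrogenolysis). The enabling feature is that the ring is two identical cinnamyl acetate units joined β to β (C3–C4) and bridged α to α by one oxygen (C2–O1–C5). The γ-oxygens are already acylated and cannot close a furofuran, so an oxidative phenol dimerisation that captures one molecule of water can make the ring and all four centres at once.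

## Retrosynthesis

15 ⇒ 14. Only protecting-group and blocking-group bonds are cut: two O–benzyl bonds and two aryl C–Br bonds. A free catechol cannot go through an oxidative coupling, and a ring with a free C5 would pair mainly at C5 and O4. So O3 carries benzyl and C5 carries bromine in 14. Both leave under H2 on palladium in one non-basic operation that spares the acetates. The forward step must not open the benzylic ring C–O bonds.

14 ⇒ two molecules of 10 and water (through 11, 12 and 13). Three bonds are cut at once: C3–C4, O1–C2 and O1–C5. A single C–O cut (cyclodehydration of a 1,4-diol) or a C2–C3 cut would leave an acyclic precursor with three or four stereocentres still to build. The threefold cut uses the mirror plane and reduces the problem to one achiral nine-carbon phenol. The forward reaction must give β–β′ pairing (not pairing at C5 or O4), water as the only oxygen nucleophile, and unlike pairing of the two β-carbons. (E)-configured monomers pair like faces and would end in the 3,4-trans ring. The monomer is therefore drawn as the (Z)-alkene 10, whose stacked pairing should be unlike.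

10 ⇒ 9 ⇒ 8. The phenol is unmasked last (O–Si cut) and the acetate is put on before (O–acyl cut). A free phenol would be acetylated together with the allylic alcohol, and a phenoxide next to an allylic acetate can expel it. The silyl ether in 9 avoids both problems. The forward steps are a standard acetylation and a buffered fluoride cleavage.

8 ⇒ 7 ⇒ 5 + 6. The C7=C8 bond is cut by a Z-selective olefination of aldehyde 5 with phosphonate 6, followed by ester reduction. An alkyne semireduction would need an aryl–alkyne coupling that collides with the C5 bromide. The olefination works from the aldehyde already present and sets the geometry kinetically. Aldehyde 5 has no stereochemistry at all.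

5 ⇒ 4 ⇒ 3 ⇒ 1 + 2. The arene is decorated in three operations: silylation of O4, bromination at C5 and benzylation of O3 with 2. The order matters. Benzylating first through the dianion of 1 puts benzyl on O3 and leaves the 4-hydroxyl free to direct bromination ortho to itself. Silylating last avoids exposing a silyl ether to basic alkylation, where it could migrate between the catechol oxygens. Each step must be regioselective on a simple benzaldehyde.

## Roads not taken

Alternative 1: The cut is C2–C3, with a lactone standing in for the two CH2OAc groups.
- Forward step: diazo lactone A1 is treated with Rh2(OAc)4. The rhodium carbene inserts into the benzylic C–H bond of the arylmethyl ether (a 1,5-insertion) and gives the cis-fused oxolane–lactone A2 with both aryls on the convex face.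
- Merits: the 3,4-cis relationship is enforced by the bicyclo[3.3.0] ring fusion, and an ether-activated benzylic C–H bond is a favoured insertion site.
- Weak points: A1 is an α-diazo lactone with a β-hydrogen, so 1,2-hydride shift to the butenolide competes. The electron-rich aryl rings invite cyclopropanation and the ether oxygen invites ylide formation. A1 needs its own stereodefined synthesis. After A2 come lactone reduction, bis-acetylation and fourfold debenzylation.
- Comparison: this road holds C3/C4 better than the chosen plan, which depends on the pairing geometry of two radicals. The chosen plan sets against it three bonds, the ring and four centres in one operation from one achiral monomer, and a product 14 that already carries both acetates.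

Alternative 2: The cuts are O1–C2 and C3–C4 in a formal [3+2] union of vinyl epoxide A3 with benzylidene malonate A4.
- Forward step: Pd2(dba)3 with a phosphine (zerovalent palladium) ionises A3 to a π-allylpalladium alkoxide. Oxa-Michael addition to A4 and closure of the malonate carbanion on the allyl terminus give A5, with 2,5-cis aryls and the vinyl group trans to the C5 aryl.
- Merits: convergent, a known cycloaddition type, clean regiochemistry and no pairing ambiguity.
- Weak points: A5 has a geminal diester at C3 and a vinyl group at C4. Reaching two CH2OAc groups needs decarboxylation, ester reduction, ozonolysis–reduction through an epimerisable aldehyde, acetylation and fourfold debenzylation. The decarboxylation sets C3 by a protonation that must place the ester cis to the C4 substituent. The mirror symmetry is not used.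
- Comparison: it is at least as good in regiocontrol and catalytic precedent. It is several steps longer after the key step and also leaves the 3,4-cis relationship to a step without built-in control, so it does not repair the one weakness of the chosen plan.

Alternative 3: The cuts are the two aryl–carbon bonds at C2 and C5; no ring is formed.
- Forward step: diacid A6 (both CH2OAc groups cis to each other and trans to the carboxyls, carved from an oxanorbornene Diels–Alder scaffold) is coupled twice with aryl bromide A7. The catalysts are Ir[dF(CF3)ppy]2(dtbbpy)PF6 and NiCl2·glyme with 4,4′-di-tert-butyl-2,2′-bipyridine under blue light. The product A8 is the tetra-O-benzyl ether of 15.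
- Merits: the 3,4-cis relationship comes ready-made from a cycloadduct. The α-oxy radicals should be arylated anti to the neighbouring CH2OAc. A8 is one hydrogenolysis from 15. The sequence is no longer than the chosen one and may be shorter.
- Weak points: two decarboxylative couplings must succeed on one molecule with an electron-rich aryl bromide. Protodecarboxylation and mono-arylation are the expected losses. A C2/C5 cis isomer cannot be corrected while the phenols are benzylated.
- Comparison: in security at C3/C4 and in step count this road is as good as or better than the chosen plan. The chosen plan sets against it a key step of a known type that builds the whole skeleton, the ring and all four centres from one monomer, with C2/C5 correctable through the free phenols. For its strengths this road is kept as the fallback for step 8.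

Key step: step 8

Assumption: the target is meso and achiral, so the descriptors of 12–15 give relative configuration; the exocyclic alkene geometry of the quinone methides 12 and 13 is left undefined because it is lost on rearomatisation.

## Route

Step 1
Reactants: 1 protocatechualdehyde (3,4-dihydroxybenzaldehyde); 2 benzyl bromide
Product: 3 3-(benzyloxy)-4-hydroxybenzaldehyde
Conditions: NaH (2.2 equiv), DMSO, 20 °C; then 2 (1.0 equiv); aq. HCl work-up
Reagents that add atoms: none
Why: Williamson etherification of the catechol dianion; the 4-phenoxide is delocalised into the para formyl group, so the single equivalent of 2 should be taken by the more basic and more nucleophilic 3-phenoxide.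

Step 2
Reactants: 3 3-(benzyloxy)-4-hydroxybenzaldehyde
Product: 4 3-(benzyloxy)-5-bromo-4-hydroxybenzaldehyde
Conditions: Br2 (1.05 equiv), NaOAc, AcOH, 20 °C
Reagents that add atoms: bromine, BrBr
Why: Electrophilic aromatic bromination directed by the free phenol; the para position is occupied by the formyl group, so substitution should occur at the one open ortho position (C5), as in the bromination of vanillin, while NaOAc buffers HBr and protects the benzyl ether.

Step 3
Reactants: 4 3-(benzyloxy)-5-bromo-4-hydroxybenzaldehyde
Product: 5 3-(benzyloxy)-5-bromo-4-(tert-butyldimethylsilyloxy)benzaldehyde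
Conditions: TBSCl, imidazole, DMF, 20 °C
Reagents that add atoms: tert-butyldimethylsilyl chloride, CC(C)(C)[Si](C)(C)Cl
Why: Standard silylation of a phenol; masking the acidic hydroxyl keeps the aldehyde electrophilic for the olefination and protects the phenol during reduction and acetylation.

Step 4
Reactants: 5 3-(benzyloxy)-5-bromo-4-(tert-butyldimethylsilyloxy)benzaldehyde; 6 methyl 2-[bis(2,2,2-trifluoroethoxy)phosphoryl]acetate
Product: 7 methyl (Z)-3-[3-(benzyloxy)-5-bromo-4-(tert-butyldimethylsilyloxy)phenyl]prop-2-enoate
Conditions: KN(SiMe3)2, 18-crown-6, THF, −78 °C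
Reagents that add atoms: none
Why: Still–Gennari variant of the Horner–Wadsworth–Emmons olefination; the electron-poor trifluoroethyl phosphonate and the dissociated potassium counter-ion make elimination faster than equilibration of the adducts, so the kinetic (Z)-enoate should form.

Step 5
Reactants: 7 methyl (Z)-3-[3-(benzyloxy)-5-bromo-4-(tert-butyldimethylsilyloxy)phenyl]prop-2-enoate
Product: 8 (Z)-3-[3-(benzyloxy)-5-bromo-4-(tert-butyldimethylsilyloxy)phenyl]prop-2-en-1-ol
Conditions: i-Bu2AlH (2.5 equiv), CH2Cl2, −78 °C; aq. KNaC4H4O6 work-up
Reagents that add atoms: none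
Why: 1,2-Reduction of an enoate to the allylic alcohol by an aluminium hydride; the alkene geometry is retained and the aryl bromide, the silyl ether and the benzyl ether are inert at this temperature.

Step 6
Reactants: 8 (Z)-3-[3-(benzyloxy)-5-bromo-4-(tert-butyldimethylsilyloxy)phenyl]prop-2-en-1-ol
Product: 9 (Z)-3-[3-(benzyloxy)-5-bromo-4-(tert-butyldimethylsilyloxy)phenyl]prop-2-en-1-yl acetate
Conditions: Ac2O, pyridine, DMAP (cat.), CH2Cl2, 0 °C
Reagents that add atoms: acetic anhydride, CC(=O)OC(C)=O
Why: Nucleophile-catalysed acylation of a primary allylic alcohol; the phenol is silylated, so only the γ-hydroxyl is acetylated.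

Step 7
Reactants: 9 (Z)-3-[3-(benzyloxy)-5-bromo-4-(tert-butyldimethylsilyloxy)phenyl]prop-2-en-1-yl acetate
Product: 10 (Z)-3-[3-(benzyloxy)-5-bromo-4-hydroxyphenyl]prop-2-en-1-yl acetate
Conditions: Bu4NF, AcOH (1:1), THF, 0 °C, dark
Reagents that add atoms: none
Why: Fluoride cleavage of an aryl silyl ether; the acetic acid buffer keeps the product as the phenol and not the phenoxide, which could expel the allylic acetate or transfer the acetyl group, and exclusion of light guards the (Z)-alkene.

Step 8
Reactants: 10 (Z)-3-[3-(benzyloxy)-5-bromo-4-hydroxyphenyl]prop-2-en-1-yl acetate (two molecules)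
Product: 14 [(2R,3S,4R,5S)-2,5-bis(3-benzyloxy-5-bromo-4-hydroxyphenyl)oxolane-3,4-diyl]bis(methylene) diacetate (meso; 2,3-trans/3,4-cis/4,5-trans), via phenoxyl radical 11 (not isolated), via meso bis-quinone methide 12 (not isolated), via hydroxy quinone methide 13 (not isolated)
Conditions: laccase from Trametes versicolor, O2 (air), acetone–NaOAc/AcOH buffer (pH 5), 20 °C, dark, 10 added slowly
Reagents that add atoms: water, O
Why: Laccase removes one electron from each molecule of 10 (O2 ends as water) to give radical 11 with spin at O4, C1, C5 and the β-carbon; the bromine at C5 and the benzyl ether at O3 leave β–β′ pairing as the productive carbon–carbon mode, which forms C3–C4 and the bis-quinone methide 12. Because both γ-oxygens are acetylated, the only nucleophile for 12 is solvent water, which adds to one benzylic carbon (O1–C2, 13); the new hydroxyl then adds to the second quinone methide in a 5-exo-trig closure (O1–C5) that rearomatises the ring and completes the oxolane. The closest known reaction type is the laccase- or peroxidase-mediated β–β dehydrodimerisation of γ-acylated 4-hydroxycinnamyl alcohols with water capture, here applied to a (Z)-configured, ring-brominated monomer. C3 and C4 are set in the radical pairing: (E)-monomers pair like faces (the resinol series, which would end as the 3,4-trans ring), because the stacked radicals turn each aryl away from the partner's CH2O group; in the (Z)-radical aryl and CH2OAc lie on the same side of the C7–C8 axis, so this clash is avoided only in the centrosymmetric unlike (Re–Si) pairing, which is expected to give meso-12 and the 3,4-cis ring. C2 follows from the face of water addition and C5 from the ring closure, each preferring the aryl anti to the adjacent CH2OAc; as either benzylic C–O bond para to the free phenol can reopen to its quinone methide, both centres can settle in the 2,3-trans/4,5-trans arrangement, which makes the aryls cis. The step therefore needs β–β′ regioselectivity (secured by Br and OBn), water as the sole oxygen nucleophile (secured by the acetates) and unlike pairing (sought through the Z alkene), and 14 should be separable from 3,4-trans isomers by chromatography.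

Step 9
Reactants: 14 [(2R,3S,4R,5S)-2,5-bis(3-benzyloxy-5-bromo-4-hydroxyphenyl)oxolane-3,4-diyl]bis(methylene) diacetate
Product: 15 [(2R,3S,4R,5S)-2,5-bis(3,4-dihydroxyphenyl)oxolane-3,4-diyl]bis(methylene) diacetate (meso; the target)
Conditions: H2 (1 atm), Pd/C, NaOAc, EtOAc–EtOH, 20 °C
Reagents that add atoms: none
Why: Hydrogenolysis of aryl benzyl ethers and hydrodebromination of aryl bromides on palladium, both faster than cleavage of the cyclic benzylic ether under neutral conditions; NaOAc traps the HBr so that the ring is not opened by acid, and no stereocentre is touched.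

## Compound list

1 | protocatechualdehyde (3,4-dihydroxybenzaldehyde) | O=Cc1ccc(O)c(O)c1 | starting material
2 | benzyl bromide | BrCc1ccccc1 | starting material
3 | 3-(benzyloxy)-4-hydroxybenzaldehyde | O=Cc1ccc(O)c(OCc2ccccc2)c1 | intermediate
4 | 3-(benzyloxy)-5-bromo-4-hydroxybenzaldehyde | O=Cc1cc(Br)c(O)c(OCc2ccccc2)c1 | intermediate
5 | 3-(benzyloxy)-5-bromo-4-(tert-butyldimethylsilyloxy)benzaldehyde | O=Cc1cc(Br)c(O[Si](C)(C)C(C)(C)C)c(OCc2ccccc2)c1 | intermediate
6 | methyl 2-[bis(2,2,2-trifluoroethoxy)phosphoryl]acetate | COC(=O)CP(=O)(OCC(F)(F)F)OCC(F)(F)F | starting material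
7 | methyl (Z)-3-[3-(benzyloxy)-5-bromo-4-(tert-butyldimethylsilyloxy)phenyl]prop-2-enoate | COC(=O)/C=C\c1cc(Br)c(O[Si](C)(C)C(C)(C)C)c(OCc2ccccc2)c1 | intermediate
8 | (Z)-3-[3-(benzyloxy)-5-bromo-4-(tert-butyldimethylsilyloxy)phenyl]prop-2-en-1-ol | OC/C=C\c1cc(Br)c(O[Si](C)(C)C(C)(C)C)c(OCc2ccccc2)c1 | intermediate
9 | (Z)-3-[3-(benzyloxy)-5-bromo-4-(tert-butyldimethylsilyloxy)phenyl]prop-2-en-1-yl acetate | CC(=O)OC/C=C\c1cc(Br)c(O[Si](C)(C)C(C)(C)C)c(OCc2ccccc2)c1 | intermediate
10 | (Z)-3-[3-(benzyloxy)-5-bromo-4-hydroxyphenyl]prop-2-en-1-yl acetate | CC(=O)OC/C=C\c1cc(Br)c(O)c(OCc2ccccc2)c1 | intermediate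
11 | 4-[(Z)-3-acetoxyprop-1-en-1-yl]-2-(benzyloxy)-6-bromophenoxyl radical | CC(=O)OC/C=C\c1cc(Br)c([O])c(OCc2ccccc2)c1 | intermediate
12 | meso-2,3-bis[(3-benzyloxy-5-bromo-4-oxocyclohexa-2,5-dien-1-ylidene)methyl]butane-1,4-diyl diacetate | CC(=O)OC[C@@H](C=C1C=C(Br)C(=O)C(OCc2ccccc2)=C1)[C@H](COC(C)=O)C=C1C=C(Br)C(=O)C(OCc2ccccc2)=C1 | intermediate
13 | 2-[(3-benzyloxy-5-bromo-4-hydroxyphenyl)(hydroxy)methyl]-3-[(3-benzyloxy-5-bromo-4-oxocyclohexa-2,5-dien-1-ylidene)methyl]butane-1,4-diyl diacetate, configuration as in 14 | CC(=O)OC[C@@H]([C@@H](O)c1cc(Br)c(O)c(OCc2ccccc2)c1)[C@H](COC(C)=O)C=C1C=C(Br)C(=O)C(OCc2ccccc2)=C1 | intermediate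
14 | [(2R,3S,4R,5S)-2,5-bis(3-benzyloxy-5-bromo-4-hydroxyphenyl)oxolane-3,4-diyl]bis(methylene) diacetate (meso) | CC(=O)OC[C@@H]1[C@H](COC(C)=O)[C@@H](c2cc(Br)c(O)c(OCc3ccccc3)c2)O[C@H]1c1cc(Br)c(O)c(OCc2ccccc2)c1 | intermediate
15 | [(2R,3S,4R,5S)-2,5-bis(3,4-dihydroxyphenyl)oxolane-3,4-diyl]bis(methylene) diacetate (meso) | CC(=O)OC[C@@H]1[C@H](COC(C)=O)[C@@H](c2ccc(O)c(O)c2)O[C@H]1c1ccc(O)c(O)c1 | target

## Step count and risks

Total step count: 9. Longest linear sequence: 9 steps (1 to 15).

Step 8 (key step). The most likely failure is like pairing of the two β-carbons. It could arise from Z-to-E equilibration of the monomer or its radical, or from an unlike preference weaker than the stacking argument predicts. Material then goes into the 3,4-trans series, which cannot be corrected afterwards. Pairing at O4 and further oxidation of the phenolic product would lower the yield as well.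

The fallback takes the 3,4-cis relationship from a ring instead of from a pairing. It sets out from benzyl bromide 2 and rejoins the route at target 15.
- Purchased exo-7-oxabicyclo[2.2.1]hept-5-ene-2,3-dicarboxylic anhydride is reduced with LiAlH4 in THF at 0 °C to exo,exo-7-oxabicyclo[2.2.1]hept-5-ene-2,3-diyldimethanol F1.
- F1 is acetylated (Ac2O, pyridine) to the exo,exo-diacetate F2.
- The ring alkene of F2 is cleaved with RuCl3 (cat.) and NaIO4 to the meso oxolane-2,5-dicarboxylic acid F3, with the CH2OAc groups cis to each other and trans to the carboxyls.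
- Purchased 4-bromocatechol is benzylated with 2 (K2CO3, DMF) to 4-bromo-1,2-bis(benzyloxy)benzene F4.
- F3 and two equivalents of F4 are joined by twofold decarboxylative arylation to the tetra-O-benzyl ether F5. The conditions are Ir[dF(CF3)ppy]2(dtbbpy)PF6, NiCl2·glyme, 4,4′-di-tert-butyl-2,2′-bipyridine, Cs2CO3 and blue light.
- Hydrogenolysis of F5 (H2, Pd/C, EtOAc) gives 15.

Step 4. The kinetic Z preference may erode, so that (E)-enoate accompanies 7 and later feeds the 3,4-trans series. The fallback sets the geometry by photochemical isomerisation instead of by the olefination. It sets out from 5 and returns at 8.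
- 5 is olefinated E-selectively with triethyl phosphonoacetate (NaH, THF) to the ethyl (E)-enoate F8.
- F8 is reduced with i-Bu2AlH to the (E)-allylic alcohol F9.
- F9 is isomerised contra-thermodynamically by triplet energy transfer (Ir(ppy)3, blue light, MeCN) to 8.

Step 7. Once the phenol is free, transient phenoxide may expel the allylic acetate through a vinylogous quinone methide. Acetyl transfer to the phenol and Z-to-E isomerisation are further risks. The fallback reverses the order and leaves the chemoselection to an enzyme. It sets out from 8 and returns at 10.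
- 8 is desilylated (Bu4NF, AcOH, THF, 0 °C) to (Z)-3-[3-(benzyloxy)-5-bromo-4-hydroxyphenyl]prop-2-en-1-ol F10.
- The primary allylic hydroxyl of F10 alone is acetylated with Candida antarctica lipase B and vinyl acetate in tert-butyl methyl ether to give 10.

Step 9. Reductive opening of the two benzylic ring C–O bonds may compete with O-debenzylation and hydrodebromination, or debromination may stay incomplete. The fallback separates the two unmaskings and avoids heterogeneous hydrogenation. It sets out from 14 and returns at 15.
- Homogeneous hydrodebromination (Pd(OAc)2, PPh3, HCO2H, Et3N, DMF, 60 °C) gives the 3-O,3′-O-dibenzyl ether F11.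
- Lewis-acid debenzylation (BCl3, pentamethylbenzene, CH2Cl2, −78 °C) gives 15.

Step 1. If dianion formation is incomplete, alkylation at O4 and twofold benzylation will compete. The fallback differentiates the two oxygens by protection. It sets out from 1 and returns at 3.
- 1 is alkylated at O4 under monoanion conditions (4-methoxybenzyl chloride, NaHCO3, NaI, DMF) to 3-hydroxy-4-[(4-methoxybenzyl)oxy]benzaldehyde F6.
- F6 is benzylated with 2 (K2CO3, DMF) to 3-(benzyloxy)-4-[(4-methoxybenzyl)oxy]benzaldehyde F7.
- CF3CO2H in CH2Cl2 at 0 °C removes the 4-methoxybenzyl group and returns 3.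

## Further compounds

F1 | step 8 | exo,exo-7-oxabicyclo[2.2.1]hept-5-ene-2,3-diyldimethanol (meso) | OC[C@@H]1[C@H](CO)[C@H]2C=C[C@@H]1O2
F2 | step 8 | exo,exo-7-oxabicyclo[2.2.1]hept-5-ene-2,3-diylbis(methylene) diacetate (meso) | CC(=O)OC[C@@H]1[C@H](COC(C)=O)[C@H]2C=C[C@@H]1O2
F3 | step 8 | (2R,3S,4R,5S)-3,4-bis(acetoxymethyl)oxolane-2,5-dicarboxylic acid (meso) | CC(=O)OC[C@@H]1[C@H](COC(C)=O)[C@@H](C(=O)O)O[C@H]1C(=O)O
F4 | step 8 | 4-bromo-1,2-bis(benzyloxy)benzene | Brc1ccc(OCc2ccccc2)c(OCc2ccccc2)c1
F5 | step 8 | [(2R,3S,4R,5S)-2,5-bis[3,4-bis(benzyloxy)phenyl]oxolane-3,4-diyl]bis(methylene) diacetate (meso) | CC(=O)OC[C@@H]1[C@H](COC(C)=O)[C@@H](c2ccc(OCc3ccccc3)c(OCc3ccccc3)c2)O[C@H]1c1ccc(OCc2ccccc2)c(OCc2ccccc2)c1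
F6 | step 1 | 3-hydroxy-4-[(4-methoxybenzyl)oxy]benzaldehyde | O=Cc1ccc(OCc2ccc(OC)cc2)c(O)c1
F7 | step 1 | 3-(benzyloxy)-4-[(4-methoxybenzyl)oxy]benzaldehyde | O=Cc1ccc(OCc2ccc(OC)cc2)c(OCc2ccccc2)c1
F8 | step 4 | ethyl (E)-3-[3-(benzyloxy)-5-bromo-4-(tert-butyldimethylsilyloxy)phenyl]prop-2-enoate | CCOC(=O)/C=C/c1cc(Br)c(O[Si](C)(C)C(C)(C)C)c(OCc2ccccc2)c1
F9 | step 4 | (E)-3-[3-(benzyloxy)-5-bromo-4-(tert-butyldimethylsilyloxy)phenyl]prop-2-en-1-ol | OC/C=C/c1cc(Br)c(O[Si](C)(C)C(C)(C)C)c(OCc2ccccc2)c1
F10 | step 7 | (Z)-3-[3-(benzyloxy)-5-bromo-4-hydroxyphenyl]prop-2-en-1-ol | OC/C=C\c1cc(Br)c(O)c(OCc2ccccc2)c1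
F11 | step 9 | [(2R,3S,4R,5S)-2,5-bis(3-benzyloxy-4-hydroxyphenyl)oxolane-3,4-diyl]bis(methylene) diacetate (meso) | CC(=O)OC[C@@H]1[C@H](COC(C)=O)[C@@H](c2ccc(O)c(OCc3ccccc3)c2)O[C@H]1c1ccc(O)c(OCc2ccccc2)c1
A1 | alternative 1 | 3-diazo-4-{[3,4-bis(benzyloxy)phenyl][3,4-bis(benzyloxy)benzyloxy]methyl}oxolan-2-one (racemic, relative configuration as in A2) | [N-]=[N+]=C1C(=O)OC[C@@H]1[C@@H](c1ccc(OCc2ccccc2)c(OCc2ccccc2)c1)OCc1ccc(OCc2ccccc2)c(OCc2ccccc2)c1
A2 | alternative 1 | cis-fused 4,6-bis[3,4-bis(benzyloxy)phenyl]tetrahydrofuro[3,4-c]furan-1-one, aryls cis to each other on the convex face (racemic) | O=C1OC[C@@H]2[C@@H](c3ccc(OCc4ccccc4)c(OCc4ccccc4)c3)O[C@@H](c3ccc(OCc4ccccc4)c(OCc4ccccc4)c3)[C@H]12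
A3 | alternative 2 | trans-2-[3,4-bis(benzyloxy)phenyl]-3-vinyloxirane (racemic) | C=C[C@@H]1O[C@H]1c1ccc(OCc2ccccc2)c(OCc2ccccc2)c1
A4 | alternative 2 | dimethyl 2-[3,4-bis(benzyloxy)benzylidene]malonate | COC(=O)C(=Cc1ccc(OCc2ccccc2)c(OCc2ccccc2)c1)C(=O)OC
A5 | alternative 2 | dimethyl 2,5-cis-bis[3,4-bis(benzyloxy)phenyl]-4-vinyloxolane-3,3-dicarboxylate, vinyl trans to the C5 aryl (racemic) | COC(=O)C1(C(=O)OC)[C@H](C=C)[C@@H](c2ccc(OCc3ccccc3)c(OCc3ccccc3)c2)O[C@H]1c1ccc(OCc2ccccc2)c(OCc2ccccc2)c1
A6 | alternative 3 | (2R,3S,4R,5S)-3,4-bis(acetoxymethyl)oxolane-2,5-dicarboxylic acid (meso) | CC(=O)OC[C@@H]1[C@H](COC(C)=O)[C@@H](C(=O)O)O[C@H]1C(=O)O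
A7 | alternative 3 | 4-bromo-1,2-bis(benzyloxy)benzene | Brc1ccc(OCc2ccccc2)c(OCc2ccccc2)c1
A8 | alternative 3 | tetra-O-benzyl ether of the target (meso) | CC(=O)OC[C@@H]1[C@H](COC(C)=O)[C@@H](c2ccc(OCc3ccccc3)c(OCc3ccccc3)c2)O[C@H]1c1ccc(OCc2ccccc2)c(OCc2ccccc2)c1
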